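**Plan**

1. Numbering used here: ring C1 (C=O), C2 (bears CH2CO2Me), C3 (=CH), C4 (OH), C5 (side chain), C6; side chain C1' (on C5) to C16'.
2. Cuts, in retrosynthetic order: C2–CH2CO2Me (Pd coupling on a 2-iodoenone); C5'–C6' (C(sp3)–C(sp2) union of a C15 tail with the ring-bearing half); C5–C1' (α'-alkylation of a ketal-masked cyclohexenedione); C8'–C9' of the tail (propargylation of geranyl bromide).
3. Enabling feature: C2'=C3'(CH3)–C4'H2–C5'H2 is what anti-Markovnikov hydroboration leaves of a 3-methyl-1,3-diene (only its C4'=C5' vinyl end is monosubstituted, boron goes to C5'), and C6'H=C7'(CH3) is a 2-methylalk-1-enyl unit that a terminal alkyne delivers as the E iodide by syn methylalumination.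
4. Forward: the only ring is bought as 1,4-dioxaspiro[4.5]dec-6-en-8-one (its C8=O becomes C4–OH, its ketal carbon becomes C1=O); dienylation, reduction, silylation, one-pot hydroboration/B-alkyl Suzuki–Miyaura union with the C15 iodide, ketal hydrolysis, α-iodination, Reformatsky–Negishi coupling, desilylation.
5. Stereochemistry: C4 and C5 are set together, cis and (4R,5R), by Ru-catalysed asymmetric hydrogenation of the racemic α'-alkyl enone under dynamic kinetic resolution; C2'=C3' comes from (E)-3-methylpent-2-en-4-yn-1-ol, C6'=C7' from the carboalumination, C10'=C11' from geranyl bromide.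

Key step: step 9

Remark: 1,4-dioxaspiro[4.5]dec-6-en-8-one and (E)-3-methylpent-2-en-4-yn-1-ol are taken as catalogue compounds; the former is otherwise one dehydrogenation step from 1,4-cyclohexanedione monoethylene ketal.

**Route**

Step 1
Reactants: 1 (2E)-1-bromo-3,7-dimethylocta-2,6-diene (geranyl bromide)
Product: 2 trimethyl[(5E)-6,10-dimethylundeca-5,9-dien-1-yn-1-yl]silane
Conditions: 1-(trimethylsilyl)propyne, n-BuLi, THF, −78 → −20 °C; then 1, −78 °C → rt
Reagents that add atoms: 1-(trimethylsilyl)propyne, CC#C[Si](C)(C)C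
Why: SN2 alkylation of the propargylic lithium reagent by the primary allylic bromide (propargylation, the silyl group steering attack to the propargylic rather than the allenic terminus) leaves the E alkene of the geranyl unit untouched and creates no stereocentre.

Step 2
Reactants: 2 trimethyl[(5E)-6,10-dimethylundeca-5,9-dien-1-yn-1-yl]silane
Product: 3 (5E)-6,10-dimethylundeca-5,9-dien-1-yne
Conditions: K2CO3, MeOH, rt
Reagents that add atoms: none
Why: Base-catalysed methanolysis of the alkynyl C–Si bond (protodesilylation) frees the terminal alkyne without affecting the two trisubstituted alkenes.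

Step 3
Reactants: 3 (5E)-6,10-dimethylundeca-5,9-dien-1-yne
Product: 5 (1E,5E)-1-iodo-2,6,10-trimethylundeca-1,5,9-triene, via alkenyldimethylalane 4 (not isolated)
Conditions: Me3Al (2 equiv), Cp2ZrCl2 (0.25 equiv), CH2Cl2, 0 °C → rt; then I2, THF, −30 → 0 °C
Reagents that add atoms: trimethylaluminium, C[Al](C)C; iodine, II
Why: Zirconium-catalysed methylalumination of the terminal alkyne (Negishi carboalumination) adds CH3 and Al syn with Al on the terminal carbon, and iodinolysis of the C–Al bond with retention should give the E iodide, the isolated trisubstituted alkenes being inert.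

Step 4
Reactants: 6 (2E)-3-methylpent-2-en-4-yn-1-ol
Product: 7 (2E)-3-methylpenta-2,4-dien-1-ol
Conditions: H2 (1 atm), Pd/CaCO3 poisoned with Pb(OAc)2, quinoline, EtOAc, rt, stopped after one equivalent of H2
Reagents that add atoms: none
Why: Semihydrogenation over the poisoned palladium catalyst (Lindlar reduction) should stop at the alkene and turn the terminal alkyne into the vinyl group without touching the stereodefined E trisubstituted alkene.

Step 5
Reactants: 7 (2E)-3-methylpenta-2,4-dien-1-ol
Product: 8 (3E)-5-bromo-3-methylpenta-1,3-diene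
Conditions: PBr3 (0.4 equiv), Et2O, −20 → 0 °C; used crude at once
Reagents that add atoms: phosphorus tribromide, BrP(Br)Br
Why: Bromination of the primary allylic alcohol through its phosphite ester with direct displacement at low temperature should keep the E geometry, and the bromide is used immediately because ionisation to the pentadienyl cation would scramble it.

Step 6
Reactants: 9 1,4-dioxaspiro[4.5]dec-6-en-8-one; 8 (3E)-5-bromo-3-methylpenta-1,3-diene
Product: 11 rac-9-[(2E)-3-methylpenta-2,4-dien-1-yl]-1,4-dioxaspiro[4.5]dec-6-en-8-one, via lithium dienolate 10 (not isolated)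
Conditions: LDA, THF, −78 °C; then 8, DMPU, −78 → −30 °C
Reagents that add atoms: none
Why: Kinetic deprotonation at C9 (the α'-position, the γ-position being blocked by the ketal) gives the cross-conjugated lithium dienolate, whose SN2 C-alkylation by the primary allylic bromide (enolate alkylation) installs the dienyl arm with its E geometry, the new C9 stereocentre being formed racemic and corrected in the next step.

Step 7
Reactants: 11 rac-9-[(2E)-3-methylpenta-2,4-dien-1-yl]-1,4-dioxaspiro[4.5]dec-6-en-8-one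
Product: 12 (8R,9R)-9-[(2E)-3-methylpenta-2,4-dien-1-yl]-1,4-dioxaspiro[4.5]dec-6-en-8-ol
Conditions: H2 (8 atm), RuCl2[(R)-binap][(S,S)-dpen] (1 mol %), KOt-Bu (10 mol %), i-PrOH, 25 °C
Reagents that add atoms: none
Why: Noyori asymmetric hydrogenation of the C=O group under dynamic kinetic resolution should funnel both enantiomers into one product, because KOt-Bu epimerises C9 through the dienolate faster than the slow enantiomer is reduced, the outer-sphere Ru–H/N–H transfer spares the enone C=C, the diene and the ketal, hydride arrives from the equatorial side to give the cis alcohol, and the catalyst antipode is the one expected, by analogy with 2-alkylcyclohexanones, to give the (8R,9R) sense.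

Step 8
Reactants: 12 (8R,9R)-9-[(2E)-3-methylpenta-2,4-dien-1-yl]-1,4-dioxaspiro[4.5]dec-6-en-8-ol
Product: 13 tert-butyl(dimethyl){[(8R,9R)-9-[(2E)-3-methylpenta-2,4-dien-1-yl]-1,4-dioxaspiro[4.5]dec-6-en-8-yl]oxy}silane
Conditions: TBSCl, imidazole, DMF, rt
Reagents that add atoms: tert-butyldimethylsilyl chloride, CC(C)(C)[Si](C)(C)Cl
Why: Imidazole-promoted silylation of the secondary allylic alcohol protects the hydroxyl for the hydroboration and for the later iodine and zinc enolate chemistry without touching either stereocentre.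

Step 9
Reactants: 13 tert-butyl(dimethyl){[(8R,9R)-9-[(2E)-3-methylpenta-2,4-dien-1-yl]-1,4-dioxaspiro[4.5]dec-6-en-8-yl]oxy}silane; 5 (1E,5E)-1-iodo-2,6,10-trimethylundeca-1,5,9-triene
Product: 15 tert-butyl(dimethyl){[(8R,9R)-9-[(2E,6E,10E)-3,7,11,15-tetramethylhexadeca-2,6,10,14-tetraen-1-yl]-1,4-dioxaspiro[4.5]dec-6-en-8-yl]oxy}silane, via B-alkyl-9-BBN adduct 14 (not isolated)
Conditions: 9-BBN (1.3 equiv), THF, 0 °C → rt; then 5, Pd(dppf)Cl2 (5 mol %), AsPh3 (10 mol %), Cs2CO3 (3 equiv), DMF/H2O, rt
Reagents that add atoms: none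
Why: 9-BBN adds across the only monosubstituted C=C of 13, the C4'=C5' vinyl end of the 3-methyl-1,3-diene, placing boron on the terminal C5', because the trisubstituted C2'=C3' alkene and the ring alkene flanked by the ketal and the silyl ether are far slower; aqueous Cs2CO3 then turns the B-alkyl-9-BBN 14 into its hydroxyborate, which passes the primary alkyl group to the alkenylpalladium iodide formed by oxidative addition of zerovalent palladium into the C–I bond of 5, and reductive elimination forges C5'–C6'. The closest known reaction type is the one-pot alkene hydroboration/B-alkyl Suzuki–Miyaura coupling with (E)-1-iodo-2-methylalk-1-enes, a standard way of joining isoprenoid and polyketide halves. No ring is closed. No stereocentre is created: the E geometry of C6'=C7' is set beforehand by the syn carboalumination and is carried through oxidative addition and reductive elimination with retention, and the E geometry of C2'=C3' is left alone because hydroboration stops at the vinyl group. The step needs chemo- and regioselective hydroboration and a coupling that outruns β-hydride elimination of the alkylpalladium; the bulk of 9-BBN, the absence of any free carbonyl or hydroxyl group in 13 (ketone as dioxolane, alcohol as silyl ether, acetate arm not yet in place) and the wide-bite-angle dppf ligand with AsPh3 should secure these.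

Step 10
Reactants: 15 tert-butyl(dimethyl){[(8R,9R)-9-[(2E,6E,10E)-3,7,11,15-tetramethylhexadeca-2,6,10,14-tetraen-1-yl]-1,4-dioxaspiro[4.5]dec-6-en-8-yl]oxy}silane
Product: 16 (4R,5R)-4-{[tert-butyl(dimethyl)silyl]oxy}-5-[(2E,6E,10E)-3,7,11,15-tetramethylhexadeca-2,6,10,14-tetraen-1-yl]cyclohex-2-en-1-one
Conditions: oxalic acid (aq.), THF, rt
Reagents that add atoms: water, O
Why: Mild acid hydrolysis of the allylic dioxolane (ketal cleavage) unveils the C1 ketone in conjugation with the ring alkene, which completes the 1,4-carbonyl transposition to the γ-silyloxy enone, while the silyl ether and the trisubstituted alkenes should survive the weak acid.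

Step 11
Reactants: 16 (4R,5R)-4-{[tert-butyl(dimethyl)silyl]oxy}-5-[(2E,6E,10E)-3,7,11,15-tetramethylhexadeca-2,6,10,14-tetraen-1-yl]cyclohex-2-en-1-one
Product: 17 (4R,5R)-4-{[tert-butyl(dimethyl)silyl]oxy}-2-iodo-5-[(2E,6E,10E)-3,7,11,15-tetramethylhexadeca-2,6,10,14-tetraen-1-yl]cyclohex-2-en-1-one
Conditions: I2, pyridine/CH2Cl2, 0 °C → rt, dark
Reagents that add atoms: iodine, II
Why: α-Iodination of the enone by reversible conjugate addition of pyridine, iodination of the resulting enolate and elimination (Baylis–Hillman-type addition–elimination) should place iodine at C2 only, the isolated alkenes adding iodine only reversibly in this non-nucleophilic medium.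

Step 12
Reactants: 17 (4R,5R)-4-{[tert-butyl(dimethyl)silyl]oxy}-2-iodo-5-[(2E,6E,10E)-3,7,11,15-tetramethylhexadeca-2,6,10,14-tetraen-1-yl]cyclohex-2-en-1-one
Product: 18 methyl 2-[(3R,4R)-3-{[tert-butyl(dimethyl)silyl]oxy}-6-oxo-4-[(2E,6E,10E)-3,7,11,15-tetramethylhexadeca-2,6,10,14-tetraen-1-yl]cyclohex-1-en-1-yl]acetate
Conditions: methyl bromoacetate, Zn dust, THF, 40 °C; then 17, Pd(dba)2 (3 mol %), P(t-Bu)3 (3 mol %), THF, rt
Reagents that add atoms: methyl bromoacetate, COC(=O)CBr
Why: Palladium-catalysed cross-coupling of the activated alkenyl iodide with the zinc enolate of methyl acetate (Negishi-type coupling of a Reformatsky reagent) forms the C2–CH2CO2Me bond at room temperature, where oxidative addition of zerovalent palladium into the electron-poor C–I bond and transmetalation are expected to outrun addition of the zinc enolate to the ketone.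

Step 13
Reactants: 18 methyl 2-[(3R,4R)-3-{[tert-butyl(dimethyl)silyl]oxy}-6-oxo-4-[(2E,6E,10E)-3,7,11,15-tetramethylhexadeca-2,6,10,14-tetraen-1-yl]cyclohex-1-en-1-yl]acetate
Product: 19 methyl 2-[(3R,4R)-3-hydroxy-6-oxo-4-[(2E,6E,10E)-3,7,11,15-tetramethylhexadeca-2,6,10,14-tetraen-1-yl]cyclohex-1-en-1-yl]acetate
Conditions: HF·pyridine, pyridine/THF, 0 °C → rt
Reagents that add atoms: none
Why: Fluoride-mediated cleavage of the silyl ether in a buffered, weakly acidic medium (desilylation) should free the C4 hydroxyl without the base that could dehydrate the γ-hydroxy enone or move the C2=C3 alkene toward the ester.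

**Compound list**

1 | (2E)-1-bromo-3,7-dimethylocta-2,6-diene (geranyl bromide) | BrC/C=C(\C)CCC=C(C)C | starting material
2 | trimethyl[(5E)-6,10-dimethylundeca-5,9-dien-1-yn-1-yl]silane | C[Si](C)(C)C#CCC/C=C(\C)CCC=C(C)C | intermediate
3 | (5E)-6,10-dimethylundeca-5,9-dien-1-yne | C#CCC/C=C(\C)CCC=C(C)C | intermediate
4 | dimethyl[(1E,5E)-2,6,10-trimethylundeca-1,5,9-trien-1-yl]alumane | C[Al](C)/C=C(\C)CC/C=C(\C)CCC=C(C)C | intermediate
5 | (1E,5E)-1-iodo-2,6,10-trimethylundeca-1,5,9-triene | I/C=C(\C)CC/C=C(\C)CCC=C(C)C | intermediate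
6 | (2E)-3-methylpent-2-en-4-yn-1-ol | OC/C=C(\C)C#C | starting material
7 | (2E)-3-methylpenta-2,4-dien-1-ol | OC/C=C(\C)C=C | intermediate
8 | (3E)-5-bromo-3-methylpenta-1,3-diene | BrC/C=C(\C)C=C | intermediate
9 | 1,4-dioxaspiro[4.5]dec-6-en-8-one | O=C1C=CC2(CC1)OCCO2 | starting material
10 | lithium 1,4-dioxaspiro[4.5]deca-6,8-dien-8-olate | [Li]OC1=CCC2(OCCO2)C=C1 | intermediate
11 | rac-9-[(2E)-3-methylpenta-2,4-dien-1-yl]-1,4-dioxaspiro[4.5]dec-6-en-8-one | O=C1C=CC2(CC1C/C=C(\C)C=C)OCCO2 | intermediate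
12 | (8R,9R)-9-[(2E)-3-methylpenta-2,4-dien-1-yl]-1,4-dioxaspiro[4.5]dec-6-en-8-ol | C1=C[C@H](O)[C@H](C/C=C(\C)C=C)CC12OCCO2 | intermediate
13 | tert-butyl(dimethyl){[(8R,9R)-9-[(2E)-3-methylpenta-2,4-dien-1-yl]-1,4-dioxaspiro[4.5]dec-6-en-8-yl]oxy}silane | C1=C[C@H](O[Si](C)(C)C(C)(C)C)[C@H](C/C=C(\C)C=C)CC12OCCO2 | intermediate
14 | 9-{(3E)-5-[(8R,9R)-8-{[tert-butyl(dimethyl)silyl]oxy}-1,4-dioxaspiro[4.5]dec-6-en-9-yl]-3-methylpent-3-en-1-yl}-9-borabicyclo[3.3.1]nonane | C1=C[C@H](O[Si](C)(C)C(C)(C)C)[C@H](C/C=C(\C)CCB3C4CCCC3CCC4)CC12OCCO2 | intermediate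
15 | tert-butyl(dimethyl){[(8R,9R)-9-[(2E,6E,10E)-3,7,11,15-tetramethylhexadeca-2,6,10,14-tetraen-1-yl]-1,4-dioxaspiro[4.5]dec-6-en-8-yl]oxy}silane | C1=C[C@H](O[Si](C)(C)C(C)(C)C)[C@H](C/C=C(\C)CC/C=C(\C)CC/C=C(\C)CCC=C(C)C)CC12OCCO2 | intermediate
16 | (4R,5R)-4-{[tert-butyl(dimethyl)silyl]oxy}-5-[(2E,6E,10E)-3,7,11,15-tetramethylhexadeca-2,6,10,14-tetraen-1-yl]cyclohex-2-en-1-one | C1=C[C@H](O[Si](C)(C)C(C)(C)C)[C@H](C/C=C(\C)CC/C=C(\C)CC/C=C(\C)CCC=C(C)C)CC1=O | intermediate
17 | (4R,5R)-4-{[tert-butyl(dimethyl)silyl]oxy}-2-iodo-5-[(2E,6E,10E)-3,7,11,15-tetramethylhexadeca-2,6,10,14-tetraen-1-yl]cyclohex-2-en-1-one | IC1=C[C@H](O[Si](C)(C)C(C)(C)C)[C@H](C/C=C(\C)CC/C=C(\C)CC/C=C(\C)CCC=C(C)C)CC1=O | intermediate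
18 | methyl 2-[(3R,4R)-3-{[tert-butyl(dimethyl)silyl]oxy}-6-oxo-4-[(2E,6E,10E)-3,7,11,15-tetramethylhexadeca-2,6,10,14-tetraen-1-yl]cyclohex-1-en-1-yl]acetate | COC(=O)CC1=C[C@H](O[Si](C)(C)C(C)(C)C)[C@H](C/C=C(\C)CC/C=C(\C)CC/C=C(\C)CCC=C(C)C)CC1=O | intermediate
19 | methyl 2-[(3R,4R)-3-hydroxy-6-oxo-4-[(2E,6E,10E)-3,7,11,15-tetramethylhexadeca-2,6,10,14-tetraen-1-yl]cyclohex-1-en-1-yl]acetate | COC(=O)CC1=C[C@H](O)[C@H](C/C=C(\C)CC/C=C(\C)CC/C=C(\C)CCC=C(C)C)CC1=O | target

**Count and risks**

Total step count: 13. Longest linear sequence: 10 steps (steps 4 to 13, from 6 to 19).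

Steps most likely to fail:

Step 7. Epimerisation at C9 may not keep pace with hydrogenation, so that the resolution stays kinetic and stalls near half conversion, or the alkoxide base may add to the enone. The fallback sets out from 11. Reduction with LiBH(s-Bu)3 in THF at −78 °C, which attacks from the equatorial side and whose 1,4-addition is hindered by the quaternary ketal carbon next to C6, should give racemic cis-9-[(2E)-3-methylpenta-2,4-dien-1-yl]-1,4-dioxaspiro[4.5]dec-6-en-8-ol F1. Lipase-catalysed acetylation (Burkholderia cepacia lipase, vinyl acetate, MTBE) is then expected, by the usual size rule for secondary alcohols with C9 as the large and C7 as the medium arm, to acylate the (8S,9S) enantiomer to (8S,9S)-9-[(2E)-3-methylpenta-2,4-dien-1-yl]-1,4-dioxaspiro[4.5]dec-6-en-8-yl acetate F2 and to leave the (8R,9R) alcohol, which is 12, where the route is rejoined.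

Step 12. The zinc enolate may add to the enone carbonyl or reduce the C–I bond faster than it transmetalates to palladium. The fallback sets out from 16 and bypasses step 11 as well. Morita–Baylis–Hillman hydroxymethylation (aqueous formaldehyde, DMAP, THF/H2O) should give (4R,5R)-4-{[tert-butyl(dimethyl)silyl]oxy}-2-(hydroxymethyl)-5-[(2E,6E,10E)-3,7,11,15-tetramethylhexadeca-2,6,10,14-tetraen-1-yl]cyclohex-2-en-1-one F3. Methyl chloroformate and pyridine should convert it into {(3R,4R)-3-{[tert-butyl(dimethyl)silyl]oxy}-6-oxo-4-[(2E,6E,10E)-3,7,11,15-tetramethylhexadeca-2,6,10,14-tetraen-1-yl]cyclohex-1-en-1-yl}methyl methyl carbonate F4. Palladium-catalysed decarboxylative carbonylation (Pd(OAc)2, PPh3, CO 10 atm, toluene, 50 °C), in which the methoxide released from the carbonate captures the acylpalladium formed at the CH2 end of the π-allyl unit, should then give 18, where the route is rejoined.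

Step 9. Transfer of the alkyl group from boron to palladium may be slow, so that protodeboronation, β-hydride elimination or homocoupling of the iodide take over, and regioisomeric boranes cannot be removed because the borane is not isolated. The fallback sets out from 13. Hydroboration as before followed by oxidation (NaBO3·4H2O) should give (3E)-5-[(8R,9R)-8-{[tert-butyl(dimethyl)silyl]oxy}-1,4-dioxaspiro[4.5]dec-6-en-9-yl]-3-methylpent-3-en-1-ol F5, which can be purified. I2, PPh3 and imidazole should give tert-butyl{[(8R,9R)-9-[(2E)-5-iodo-3-methylpent-2-en-1-yl]-1,4-dioxaspiro[4.5]dec-6-en-8-yl]oxy}dimethylsilane F6. Zinc insertion (Zn dust, LiCl, THF, 40 °C) should give iodo{(3E)-5-[(8R,9R)-8-{[tert-butyl(dimethyl)silyl]oxy}-1,4-dioxaspiro[4.5]dec-6-en-9-yl]-3-methylpent-3-en-1-yl}zinc F7 (not isolated), and its Negishi homoallyl–alkenyl coupling with 5 (Pd(dppf)Cl2, THF/NMP, rt) should give 15, where the route is rejoined.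

**Further compounds**

F1 | step 7 | racemic cis-9-[(2E)-3-methylpenta-2,4-dien-1-yl]-1,4-dioxaspiro[4.5]dec-6-en-8-ol ((8R,9R) and (8S,9S)) | C1=C[C@H](O)[C@H](C/C=C(\C)C=C)CC12OCCO2.C1=C[C@@H](O)[C@@H](C/C=C(\C)C=C)CC12OCCO2
F2 | step 7 | (8S,9S)-9-[(2E)-3-methylpenta-2,4-dien-1-yl]-1,4-dioxaspiro[4.5]dec-6-en-8-yl acetate | C1=C[C@@H](OC(C)=O)[C@@H](C/C=C(\C)C=C)CC12OCCO2
F3 | step 12 | (4R,5R)-4-{[tert-butyl(dimethyl)silyl]oxy}-2-(hydroxymethyl)-5-[(2E,6E,10E)-3,7,11,15-tetramethylhexadeca-2,6,10,14-tetraen-1-yl]cyclohex-2-en-1-one | OCC1=C[C@H](O[Si](C)(C)C(C)(C)C)[C@H](C/C=C(\C)CC/C=C(\C)CC/C=C(\C)CCC=C(C)C)CC1=O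
F4 | step 12 | {(3R,4R)-3-{[tert-butyl(dimethyl)silyl]oxy}-6-oxo-4-[(2E,6E,10E)-3,7,11,15-tetramethylhexadeca-2,6,10,14-tetraen-1-yl]cyclohex-1-en-1-yl}methyl methyl carbonate | COC(=O)OCC1=C[C@H](O[Si](C)(C)C(C)(C)C)[C@H](C/C=C(\C)CC/C=C(\C)CC/C=C(\C)CCC=C(C)C)CC1=O
F5 | step 9 | (3E)-5-[(8R,9R)-8-{[tert-butyl(dimethyl)silyl]oxy}-1,4-dioxaspiro[4.5]dec-6-en-9-yl]-3-methylpent-3-en-1-ol | C1=C[C@H](O[Si](C)(C)C(C)(C)C)[C@H](C/C=C(\C)CCO)CC12OCCO2
F6 | step 9 | tert-butyl{[(8R,9R)-9-[(2E)-5-iodo-3-methylpent-2-en-1-yl]-1,4-dioxaspiro[4.5]dec-6-en-8-yl]oxy}dimethylsilane | C1=C[C@H](O[Si](C)(C)C(C)(C)C)[C@H](C/C=C(\C)CCI)CC12OCCO2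
F7 | step 9 | iodo{(3E)-5-[(8R,9R)-8-{[tert-butyl(dimethyl)silyl]oxy}-1,4-dioxaspiro[4.5]dec-6-en-9-yl]-3-methylpent-3-en-1-yl}zinc | C1=C[C@H](O[Si](C)(C)C(C)(C)C)[C@H](C/C=C(\C)CC[Zn]I)CC12OCCO2
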